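The earlier runs and the new flask come from a simulation on assumed constants.

In a one-step world, substrate and partner give target, which climbs to the partner charge and stays there. Beta does otherwise: target reads 17.6% at 1.00 h and 7.0% at 8.00 h. Gamma also turns over, after a reading of 38.4% at 2.00 h. Target therefore passes on to something unseen, and in beta the readings level off. Call the plateau share s the target at rest, in percent of substrate charged, per equivalent of partner charged.

in all of them: substrate 0.30 M; initiator 10 mol%

| flask | partner | remark | time |
|---|---|---|---|
| beta | 0.29 equiv | run made earlier |  |
| gamma | 1.3 equiv | run made earlier |  |
| violet | 0.250 equiv |  | 15 h |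
| teal | 0.500 equiv |  | 15 h |
| red | 1.00 equiv |  | 15 h |

- beta (time / h: target / %): 1.00: 17.6; 2.00: 12.0; 3.00: 9.1; 4.00: 8.0; 5.00: 7.6; 6.00: 7.5; 8.00: 7.0
- gamma (time / h: target / %): 0.417: 19.2; 1.00: 33.2; 2.00: 38.4; 3.00: 34.9; 5.00: 29.1; 6.00: 27.7; 8.00: 25.1

(each reading ± 0.5 percentage points)

- the numbers in the tables scatter with a standard deviation of 0.5 percentage points
- "hardly changes" means that all values lie within two and a half points (for a concentration: within two and a half percent of the largest)

* amount of target at the end, in percent of the substrate charged for violet, teal, red, in this order
* the course of these numbers from the first flask to the last (rises, then falls / hardly changes / rises all the way / falls all the way / falls, then rises)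

The reckoning here takes the given numbers in turn. Substrate at 0.30 M and initiator at 10 mol% stand as in beta and gamma, so they bring no correction. Partner enters in proportion, as the limiting reagent in violet and teal. Time matters little for violet and teal, which stand close to beta: beta's excess over its last reading shrinks with a half-life of 0.861 h, as read, much shorter than 15 h. Putting that half-life back in, the excess left at 8.00 h is 0.04 percentage points, less than the scatter, so the plateau reading stands unmoved. That reading does count: its scatter moves the reckoned red by 1.7 points and the reckoned violet by 0.43 points.

The plateau share, target at rest per partner charged, is then 24.1% as read from beta. The reckoning gives 6.03%, 12.1% and 24.1%, a steady rise. Gamma's last reading stands 0.96 points above the last of these and is still falling.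

The forecast gives 6%, 12% and 20%, lower than this reckoning at red, with the course rises all the way, and says “The row rises throughout”. The flasks give 6.10%, 12.2% and 24.4%; the course rises all the way.

    initiator → 2 initiating radical (k = 2.30 × 10⁻⁴ h⁻¹)
    substrate + initiating radical → capped initiator + first chain carrier (k = 97000 M⁻¹ s⁻¹)
    partner + first chain carrier ⇌ target + second chain carrier (K = 0.450, k = 36000 M⁻¹ s⁻¹)
    substrate + second chain carrier → released group + first chain carrier (k = 47000 M⁻¹ s⁻¹)
    2 second chain carrier → ended chains (k = 1.40 × 10⁸ M⁻¹ s⁻¹)
    target ⇌ isomer of the product (K = 3.10, k = 0.680 h⁻¹)

Red holds 24.4% of target beside 75.6% of isomer of the product at 15.0 h. With the passing of target into isomer of the product taken away, both ways, red ends at >99.9% target, so this step is the reason for 100% of what is missing. Carried over, the remainder of the plateau share gives 75.9% of isomer of the product in red and 19.0% in violet, where the flask holds 18.9%.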